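## The problem

The target 20 is a (1S,2R,3R)-1-aryltetralin lignan diacetate, numbered here as follows: ring B is C1–C4; ring A is C4a, C5–C8, C8a with OMe on C6 and OH on C7; ring C, the 4-hydroxy-3,5-dimethoxyphenyl group, sits on C1 through C1'; the acetoxymethyl carbons are C9 on C2 and C9' on C3; C4 is a methylene. A synthesis has to fuse ring B to ring A through the C1–C8a bond, para to the C6 methoxy group, and has to line up three contiguous stereocentres, all trans, as one enantiomer. C3 is the best place to fix absolute configuration, because it is neither benzylic nor enolisable in the final skeleton, and C2 and C1 can then be set relative to it, since the all-trans isomer is the one in which every substituent avoids its neighbour. The two primary acetates do not survive base, hydride or organometallic reagents and can migrate to a free phenol. The two phenols and the doubly benzylic C1–H are easily oxidised, and three aryl methyl ethers rule out ether-cleaving Lewis acids late in the route, so the acetates must come late and the phenols must be freed last under neutral conditions. The enabling feature is twofold: C1 is benzylic to ring C and para to its oxygen, so a cation there is well stabilised and lies within six-membered reach of C8a; and C9 is 1,4-related to the C9' oxygen (C9–C2–C3–C9'–O), so a one-carbon electrophile carried on that oxygen reaches C2 through a five-membered ring. A C1=C2 double bond in an open chain can therefore be turned into ring B, the C2–C9 bond and the C1 and C2 stereocentres in one cationic event.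

## Retrosynthesis

**20 from 19 and 18.** No skeletal bond is cut at first. The phenols are traced back to the benzyl ethers of diacetate 19 and the acetates to diol 18. Hydrogenolysis is placed last because it is neutral, so the acetates neither hydrolyse nor migrate; acid-labile phenol masks would endanger the esters or the aryl methyl ethers. Acetylating 18 while both phenols are benzylated removes any O-selectivity question. The forward steps only have to leave the C1–H bond and the esters alone.

**18 from 16.** The C9 and C9' oxygens are reconnected: C9 is raised to the aldehyde level and tied to the C9' oxygen as methyl acetal 16, which opens through lactol 17. The neighbouring oxidation levels are worse. Holding C9 at the alcohol level inside a cyclic ether would call for an ether cleavage that the aryl ethers would not tolerate. Raising it to the acid level would demand an acylium-type electrophile one step earlier. The acetal yields to dilute acid and NaBH4, and it puts a one-carbon unit on oxygen, which is the retron for the key cut.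

**16 from 13 and 14.** Two bonds are cut, C2–C9 and C1–C8a. This opens the tetrahydrofuran and ring B and removes the C1 and C2 stereocentres. What remains is the open-chain (E)-homoallylic alcohol 13 with C3 as its only stereocentre, plus trimethyl orthoformate 14 as the source of C9; the two are joined in the flask as mixed orthoformate 15. Cutting C1–C8a alone would leave C2 and its C9 branch to be made separately, and cutting C1–C1' would bring back an intermolecular arylation. The double cut is preferred because one ionisation pays for two bonds, two rings and two stereocentres. The forward reaction must ionise the orthoformate, add the carbenium carbon to C2 and not C1, close ring B at C8a, and pass the C3 configuration on to C2 and C1.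

**13 from 12, and 12 from 8 and 10.** With C9' seen as a masked carboxyl, C3 is alpha to a carbonyl and the C3–C4 bond is cut as an enolate alkylation. Imide 12 comes from the (E)-styrylacetyl imide 8 and O-benzylvanillyl bromide 10, with (R)-4-benzyl-2-oxazolidinone 6 fixing C3. This cut is preferred to C2–C3 or the alkene because the electrophile is a reactive benzylic bromide and alpha attack keeps the styrene conjugation. The forward step must alkylate dienolate 11 at the alpha carbon on the face away from the auxiliary's benzyl group without letting the acidic product equilibrate. LiBH4 then frees 13 and returns 6.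

**8 from 5 and 6; 5 from 2 and 3; 2 from 1; 10 from 9.** The remaining cuts are the imide C–N bond, activated through mixed anhydride 7, and the C1=C2 double bond. Acid 5 comes from the Wittig reaction of aldehyde 2 with ylide 4, made from phosphonium salt 3; this delivers C2, C3 and C9' in one piece and places the double bond in conjugation with ring C. Aldehyde 2 is the benzyl ether of syringaldehyde 1, and bromide 10 comes from 4-benzyloxy-3-methoxybenzyl alcohol 9. All building blocks are simple benzenoid or one-carbon compounds.

## Roads not taken

Alternative 1: Ring A is taken apart. Cutting C4a–C8a and C7–C8 leaves furyl ynone A2, in which a 4-methoxyfuran-2-yl group hangs on C4 and C1 is the carbonyl of an ethynyl ketone. On heating, the furan termini C4a and C7 would add across the alkyne carbons C8a and C8 and close ring B. The oxygen bridge would then open towards the methoxy-stabilised C4a cation to give tetralone A1 with the C7 phenol free.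
- Merits: the step is thermal and acid-free, the methoxy/hydroxy pattern of ring A follows from the furan without any regiochemical question, and the ring A phenol never needs protection. In these respects it is better than the chosen plan, whose Friedel–Crafts closure must pick C8a and whose phenols travel as benzyl ethers.
- Weak points: A1 has neither ring C nor the C1 stereocentre. An aryl organometallic would have to add to the C1 ketone in the presence of two acetates and a phenol. The resulting tertiary benzylic centre would then have to be reduced with ring C ending trans to C9, whereas hydride delivery anti to the C2 substituent leads to the cis relationship. The key step creates no stereocentre, so C2 and C3 must both be set in A2, where C2 is alpha to an ynone and open to epimerisation.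
- Comparison: against the cleaner ring A construction, the chosen plan delivers ring C, ring B, C1 and C2 in its key step from a precursor with one stereocentre, and only three operations follow it.

Alternative 2: C1 is cut from both aryl groups, C1–C8a and C1–C1'. The precursor is methyl acetal A4, a 2-methoxytetrahydrofuran in which C1 is the acetal carbon tied to the C9' oxygen, C2 carries the acetoxymethyl group and C3 the protected vanillyl arm. Ring C comes from syringol A5. BF3·OEt2 would ionise the acetal and ring A would close ring B on C1. The cyclic benzylic ether so formed would ionise again, releasing the C9' hydroxyl, and A5 would attack through its para carbon to give A3.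
- Merits: the key step has the better precedent, since Friedel–Crafts arylation of lactol ethers and benzylic ethers by electron-rich arenes is established. Ring C enters from a bulk phenol without protection. Only two operations would follow A3 (acetylation of the C9' alcohol beside the hindered phenol, then hydrogenolysis), against three in the chosen plan.
- Weak points: A4 must be made with C2 and C3 already set, cis on the five-membered ring, so two stereocentres must be secured where the chosen plan needs one. The C1 configuration rests on an intermolecular attack on a secondary benzylic cation next to C2. Loss of the C2 proton from that cation is a competing exit that would erase C2; participation by the C9 acetate may help but cannot be counted on. The C9/C9' differentiation in A3 is of no use for a target with two acetates.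
- Comparison: against the stronger precedent, the chosen plan has a shorter and stereochemically lighter approach to its cyclisation substrate and sets each new stereocentre in an intramolecular, ring-constrained event.

Alternative 3: The cut is at C2–C9 and C3–C9' together; both side-chain carbons arrive by carbonylation across the C2=C3 double bond of 1-aryl-1,4-dihydronaphthalene A7. Under divalent palladium catalysis (Pd(OCOCF3)2 with a diimine ligand) and a quinone reoxidant, the alkene would be bis(methoxycarbonylated). Base added to the same pot would then equilibrate the diester to all-trans A6.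
- Merits: two carbons come from the cheapest source in one catalytic step, and in carbon economy this road is better than the chosen plan. Thermodynamic control makes any kinetic diastereomer converge on the all-equatorial diester as long as C1 holds. Hydride reduction of A6 would give diol 18, so the endgame is the same length.
- Weak points: the key step closes no ring, so the whole tetralin with ring C and the C1 stereocentre must already exist in A7 as one enantiomer; the hard part is moved, not solved. A7 is poorly matched to the conditions. Its C1–H is doubly benzylic and allylic, and under an oxidising palladium system aromatisation of ring B and migration of the double bond into conjugation are both likely, each destroying C1. A 1,2-disubstituted cyclic alkene is a slow substrate for this carbonylation, and the electron-rich arenes invite palladation.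
- Comparison: against the elegant carbon source, the chosen plan builds ring B and two stereocentres in the key step from an open-chain precursor whose single stereocentre is configurationally robust.

Key step: step 7

Remark: 4-benzyloxy-3-methoxybenzyl alcohol 9, (R)-4-benzyl-2-oxazolidinone 6 and phosphonium salt 3 are treated as catalogue compounds.
Remark: C9 of 16 and 17 forms as both epimers and is left undefined in their SMILES; it becomes a methylene in step 8.

## Route

Step 1
Reactants: 1 syringaldehyde (4-hydroxy-3,5-dimethoxybenzaldehyde)
Product: 2 4-benzyloxy-3,5-dimethoxybenzaldehyde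
Conditions: BnBr, K2CO3, DMF, 60 °C
Reagents that add atoms: benzyl bromide, BrCc1ccccc1
Why: Williamson ether synthesis; K2CO3 forms the phenoxide of 1, which is alkylated by benzyl bromide while the aldehyde is inert.

Step 2
Reactants: 2 4-benzyloxy-3,5-dimethoxybenzaldehyde; 3 (2-carboxyethyl)triphenylphosphonium bromide
Product: 5 (E)-4-(4-benzyloxy-3,5-dimethoxyphenyl)but-3-enoic acid, via phosphorus ylide 4 (not isolated)
Conditions: 3, NaN(SiMe3)2 (2.1 equiv), THF, 0 °C; then 2, −78 °C → rt; dilute HCl work-up
Reagents that add atoms: none
Why: Wittig olefination with the ylide carboxylate 4; ylides carrying a nearby carboxylate are known to give mainly (E)-alkenes with aryl aldehydes, and the β,γ-position of the double bond is held by conjugation with ring C. No stereocentre is formed.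

Step 3
Reactants: 5 (E)-4-(4-benzyloxy-3,5-dimethoxyphenyl)but-3-enoic acid; 6 (R)-4-benzyl-1,3-oxazolidin-2-one
Product: 8 (R)-4-benzyl-3-[(E)-4-(4-benzyloxy-3,5-dimethoxyphenyl)but-3-enoyl]-1,3-oxazolidin-2-one, via mixed pivalic anhydride 7 (not isolated)
Conditions: t-BuCOCl, Et3N, THF, −20 °C; then 6, LiCl, −20 °C → rt
Reagents that add atoms: none
Why: N-acylation of an oxazolidinone through the mixed pivalic anhydride with LiCl and Et3N; 6 attacks the less hindered carbonyl of 7. The double bond should stay in the β,γ-position because that isomer is conjugated with the arene.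

Step 4
Reactants: 9 4-benzyloxy-3-methoxybenzyl alcohol
Product: 10 4-benzyloxy-3-methoxybenzyl bromide
Conditions: PBr3, Et2O, 0 °C
Reagents that add atoms: phosphorus tribromide, BrP(Br)Br
Why: Conversion of an electron-rich benzylic alcohol into the bromide by PBr3 (substitution via the phosphite ester); 10 is used at once because such bromides do not store well.

Step 5
Reactants: 8 (R)-4-benzyl-3-[(E)-4-(4-benzyloxy-3,5-dimethoxyphenyl)but-3-enoyl]-1,3-oxazolidin-2-one; 10 4-benzyloxy-3-methoxybenzyl bromide
Product: 12 (R)-4-benzyl-3-[(2R,3E)-2-(4-benzyloxy-3-methoxybenzyl)-4-(4-benzyloxy-3,5-dimethoxyphenyl)but-3-enoyl]-1,3-oxazolidin-2-one, via sodium dienolate 11 (not isolated)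
Conditions: NaN(SiMe3)2 (0.98 equiv), THF, −78 °C; then 10, −78 → −45 °C; AcOH quench at −78 °C
Reagents that add atoms: none
Why: Evans asymmetric alkylation: the chelated (Z)-sodium enolate 11, here a dienolate, reacts at its alpha carbon with the benzylic bromide on the face opposite the benzyl group of the auxiliary, which for the (R)-auxiliary sets C3 as (R). Alpha attack keeps the styrene conjugation; a slight deficit of base and a cold quench guard the acidic new C3–H.

Step 6
Reactants: 12 (R)-4-benzyl-3-[(2R,3E)-2-(4-benzyloxy-3-methoxybenzyl)-4-(4-benzyloxy-3,5-dimethoxyphenyl)but-3-enoyl]-1,3-oxazolidin-2-one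
Product: 13 (2R,3E)-2-(4-benzyloxy-3-methoxybenzyl)-4-(4-benzyloxy-3,5-dimethoxyphenyl)but-3-en-1-ol
Conditions: LiBH4, MeOH (1 equiv), Et2O, 0 °C
Reagents that add atoms: none
Why: Reductive cleavage of the N-acyl oxazolidinone by LiBH4 at the exocyclic carbonyl gives the primary alcohol and returns 6; the conditions are not basic enough to touch C3 or to move the double bond.

Step 7
Reactants: 13 (2R,3E)-2-(4-benzyloxy-3-methoxybenzyl)-4-(4-benzyloxy-3,5-dimethoxyphenyl)but-3-en-1-ol; 14 trimethyl orthoformate
Product: 16 (1S,2R,3R)-7-benzyloxy-1-(4-benzyloxy-3,5-dimethoxyphenyl)-6-methoxytetralin trans-fused across C2–C3 to a 2-methoxytetrahydrofuran (C9 on C2 as CH(OMe)–O–C9'; all-trans; both C9 epimers), via mixed orthoformate 15 (not isolated)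
Conditions: 14 (excess), pyridinium p-toluenesulfonate (cat.), 40 °C, then Et3N, evaporation; Me3SiOTf (1.2 equiv), 2,6-di-tert-butyl-4-methylpyridine (1.5 equiv), CH2Cl2, −78 → −40 °C; Et3N–MeOH quench at −40 °C
Reagents that add atoms: none
Why: Proposed new method: Me3SiOTf should abstract methoxide from mixed orthoformate 15 to give a dialkoxycarbenium ion at C9, which the electron-rich (E)-styrene attacks through C2 so that the charge moves to C1, stabilised by the para oxygen of ring C, after which ring A captures C1 through C8a and the hindered pyridine takes up the proton. The closest known reaction type is the aldehyde- or acetal-initiated Prins cyclisation of aryl-substituted homoallylic alcohols terminated by Friedel–Crafts alkylation, together with the addition of orthoformate-derived dialkoxycarbenium ions to enol ethers; their combination on a styrene is the untested part. The tetrahydrofuran closes in a 5-exo mode with respect to the alkene (C9, O, C9', C3 and C2 in the ring, C1 outside), preferred over 6-endo attack at C1 because only the former gives a benzylic cation. Ring B closes by a six-membered Friedel–Crafts alkylation in which the arene bond C4a–C8a becomes part of the new ring; direct attack of ring A on C9 would need a seven-membered ring and should be slower. C2 is controlled by C3: in the envelope transition state the C4 arm on C3 and the C1 carbon on C2 lie trans and pseudo-equatorial. C1 is controlled by C2 and C3: the planar cation closes through a half-chair with ring C equatorial and trans to C9, as in the acid-mediated closure of benzylic cations on trans-disubstituted butyrolactones to trans-fused aryltetralins. The step needs attack on ring A at C8a and not at the carbon between the side chain and the methoxy group, which the para-directing methoxy group and lower hindrance secure, it needs C3 to stay intact, which the dialkoxycarbenium ion favours because a 2-oxonia-Cope shift would exchange it for a far less stabilised O-alkyl formaldehyde oxocarbenium ion, and it needs the styrene not to be protonated and cyclised without C9, which the hindered base secures by keeping free acid low.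

Step 8
Reactants: 16 (1S,2R,3R)-7-benzyloxy-1-(4-benzyloxy-3,5-dimethoxyphenyl)-6-methoxytetralin trans-fused across C2–C3 to a 2-methoxytetrahydrofuran
Product: 18 [(1S,2R,3R)-7-benzyloxy-1-(4-benzyloxy-3,5-dimethoxyphenyl)-6-methoxy-1,2,3,4-tetrahydronaphthalene-2,3-diyl]dimethanol, via lactol 17 (not isolated)
Conditions: HCl (cat.), THF–H2O, rt; then NaHCO3 to pH 7, NaBH4 (excess), 0 °C
Reagents that add atoms: water, O
Why: Acid hydrolysis of a 2-methoxytetrahydrofuran (a furanoside-type acetal) gives lactol 17, whose open hydroxy aldehyde form is reduced by NaBH4 to the primary alcohol. C9 ceases to be stereogenic, and C1–C3 should be untouched if the aldehyde is reduced as soon as it is set free.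

Step 9
Reactants: 18 [(1S,2R,3R)-7-benzyloxy-1-(4-benzyloxy-3,5-dimethoxyphenyl)-6-methoxy-1,2,3,4-tetrahydronaphthalene-2,3-diyl]dimethanol
Product: 19 [(1S,2R,3R)-7-benzyloxy-1-(4-benzyloxy-3,5-dimethoxyphenyl)-6-methoxy-1,2,3,4-tetrahydronaphthalene-2,3-diyl]bis(methylene) diacetate
Conditions: Ac2O, pyridine, DMAP (cat.), CH2Cl2, rt
Reagents that add atoms: acetic anhydride, CC(=O)OC(C)=O
Why: Acetylation of two primary alcohols with Ac2O under DMAP catalysis; both phenols are benzyl-protected, so no selectivity is required.

Step 10
Reactants: 19 [(1S,2R,3R)-7-benzyloxy-1-(4-benzyloxy-3,5-dimethoxyphenyl)-6-methoxy-1,2,3,4-tetrahydronaphthalene-2,3-diyl]bis(methylene) diacetate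
Product: 20 [(1S,2R,3R)-7-hydroxy-1-(4-hydroxy-3,5-dimethoxyphenyl)-6-methoxy-1,2,3,4-tetrahydronaphthalene-2,3-diyl]bis(methylene) diacetate
Conditions: H2 (1 atm), 10% Pd/C, EtOAc–EtOH, rt
Reagents that add atoms: none
Why: Hydrogenolysis of aryl benzyl ethers over Pd/C under neutral conditions; acetates, aryl methyl ethers and the C1–H bond are not affected, and the absence of base prevents acetyl migration to the freed phenols.

## Compound list

1 | syringaldehyde (4-hydroxy-3,5-dimethoxybenzaldehyde) | COc1cc(C=O)cc(OC)c1O | starting material
2 | 4-benzyloxy-3,5-dimethoxybenzaldehyde | COc1cc(C=O)cc(OC)c1OCc1ccccc1 | intermediate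
3 | (2-carboxyethyl)triphenylphosphonium bromide | OC(=O)CC[P+](c1ccccc1)(c1ccccc1)c1ccccc1.[Br-] | starting material
4 | phosphorus ylide formed in the flask: sodium 3-(triphenylphosphoranylidene)propanoate | [Na+].[O-]C(=O)CC=P(c1ccccc1)(c1ccccc1)c1ccccc1 | intermediate
5 | (E)-4-(4-benzyloxy-3,5-dimethoxyphenyl)but-3-enoic acid | COc1cc(/C=C/CC(=O)O)cc(OC)c1OCc1ccccc1 | intermediate
6 | (R)-4-benzyl-1,3-oxazolidin-2-one | O=C1N[C@H](Cc2ccccc2)CO1 | starting material
7 | mixed pivalic anhydride of 5, formed in the flask | COc1cc(/C=C/CC(=O)OC(=O)C(C)(C)C)cc(OC)c1OCc1ccccc1 | intermediate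
8 | (R)-4-benzyl-3-[(E)-4-(4-benzyloxy-3,5-dimethoxyphenyl)but-3-enoyl]-1,3-oxazolidin-2-one | COc1cc(/C=C/CC(=O)N2[C@H](Cc3ccccc3)COC2=O)cc(OC)c1OCc1ccccc1 | intermediate
9 | 4-benzyloxy-3-methoxybenzyl alcohol | COc1cc(CO)ccc1OCc1ccccc1 | starting material
10 | 4-benzyloxy-3-methoxybenzyl bromide | COc1cc(CBr)ccc1OCc1ccccc1 | intermediate
11 | sodium (Z)-dienolate of 8, formed in the flask | COc1cc(/C=C/C=C(\[O-])N2[C@H](Cc3ccccc3)COC2=O)cc(OC)c1OCc1ccccc1.[Na+] | intermediate
12 | (R)-4-benzyl-3-[(2R,3E)-2-(4-benzyloxy-3-methoxybenzyl)-4-(4-benzyloxy-3,5-dimethoxyphenyl)but-3-enoyl]-1,3-oxazolidin-2-one | COc1cc(C[C@@H](C(=O)N2[C@H](Cc3ccccc3)COC2=O)/C=C/c2cc(OC)c(OCc3ccccc3)c(OC)c2)ccc1OCc1ccccc1 | intermediate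
13 | (2R,3E)-2-(4-benzyloxy-3-methoxybenzyl)-4-(4-benzyloxy-3,5-dimethoxyphenyl)but-3-en-1-ol | COc1cc(C[C@@H](CO)/C=C/c2cc(OC)c(OCc3ccccc3)c(OC)c2)ccc1OCc1ccccc1 | intermediate
14 | trimethyl orthoformate | COC(OC)OC | starting material
15 | mixed orthoformate formed in the flask: dimethyl (2R,3E)-2-(4-benzyloxy-3-methoxybenzyl)-4-(4-benzyloxy-3,5-dimethoxyphenyl)but-3-en-1-yl orthoformate | COc1cc(C[C@@H](COC(OC)OC)/C=C/c2cc(OC)c(OCc3ccccc3)c(OC)c2)ccc1OCc1ccccc1 | intermediate
16 | (1S,2R,3R)-7-benzyloxy-1-(4-benzyloxy-3,5-dimethoxyphenyl)-6-methoxytetralin trans-fused across C2–C3 to a 2-methoxytetrahydrofuran (C9 on C2 as CH(OMe)–O–C9'; all-trans; both C9 epimers) | COc1cc2c(cc1OCc1ccccc1)[C@H](c1cc(OC)c(OCc3ccccc3)c(OC)c1)[C@@H](C(OC)O4)[C@H](C4)C2 | intermediate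
17 | lactol corresponding to 16 (C9 as CH(OH)–O–C9'; both C9 epimers), formed in the flask | COc1cc2c(cc1OCc1ccccc1)[C@H](c1cc(OC)c(OCc3ccccc3)c(OC)c1)[C@@H](C(O)O4)[C@H](C4)C2 | intermediate
18 | [(1S,2R,3R)-7-benzyloxy-1-(4-benzyloxy-3,5-dimethoxyphenyl)-6-methoxy-1,2,3,4-tetrahydronaphthalene-2,3-diyl]dimethanol | COc1cc2c(cc1OCc1ccccc1)[C@H](c1cc(OC)c(OCc3ccccc3)c(OC)c1)[C@@H](CO)[C@H](CO)C2 | intermediate
19 | [(1S,2R,3R)-7-benzyloxy-1-(4-benzyloxy-3,5-dimethoxyphenyl)-6-methoxy-1,2,3,4-tetrahydronaphthalene-2,3-diyl]bis(methylene) diacetate | COc1cc2c(cc1OCc1ccccc1)[C@H](c1cc(OC)c(OCc3ccccc3)c(OC)c1)[C@@H](COC(C)=O)[C@H](COC(C)=O)C2 | intermediate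
20 | [(1S,2R,3R)-7-hydroxy-1-(4-hydroxy-3,5-dimethoxyphenyl)-6-methoxy-1,2,3,4-tetrahydronaphthalene-2,3-diyl]bis(methylene) diacetate | COc1cc2c(cc1O)[C@H](c1cc(OC)c(O)c(OC)c1)[C@@H](COC(C)=O)[C@H](COC(C)=O)C2 | target

## Step count and risks

Total step count: 10. Longest linear sequence: 9 steps (steps 1, 2, 3, 5, 6, 7, 8, 9, 10); step 4 is a one-step side branch.

**Step 7 (key step).** The dialkoxycarbenium ion may be too stabilised to add to the styrene. Dealkylation to a formate ester, loss of the homoallylic alkoxide in place of methoxide, transfer of the one-carbon unit between molecules, or acid-induced hydroarylation of the styrene without C9 could then take over. Poor diastereocontrol at C2 is the second concern, because nothing later corrects it. Fallback, from 13 to 20: the formaldehyde variant of the same cascade is the known Prins and Friedel–Crafts reaction of aryl homoallylic alcohols. Alcohol 13 with paraformaldehyde and Me3SiOTf in CH2Cl2 should give the (1S,2R,3R)-tetralin in which C9 and C9' are joined through oxygen as a trans-fused tetrahydrofuran F1. C9 then enters at the alcohol level and the ether must be cleaved. Ac2O with catalytic FeCl3 should open the ether ring of F1 to the two primary acetates and at the same time exchange the benzyl ethers for aryl acetates, giving the tetraacetate [(1S,2R,3R)-7-acetoxy-1-(4-acetoxy-3,5-dimethoxyphenyl)-6-methoxy-1,2,3,4-tetrahydronaphthalene-2,3-diyl]bis(methylene) diacetate F2. Pyrrolidine in MeCN should then remove the two aryl acetates of F2 selectively and rejoin the route at 20. This trades the mild endgame for an acetolysis beside electron-rich arenes, which is why it is the reserve.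

**Step 5.** Alkylation of the aryl-conjugated dienolate 11 may suffer from low reactivity, from competing attack through the γ-carbon, or from proton exchange between enolate and the more acidic product, which would erode the C3 configuration and allow dialkylation. Fallback, from 6, 10 and 2 to 13: set the stereocentre on the simpler crotonyl system and attach ring C afterwards. Acylation of 6 with crotonyl chloride (n-BuLi, THF, −78 °C) gives (R)-4-benzyl-3-[(E)-but-2-enoyl]-1,3-oxazolidin-2-one F3. Deconjugative alpha-alkylation of the sodium dienolate of F3 with 10 gives (R)-4-benzyl-3-[(2R)-2-(4-benzyloxy-3-methoxybenzyl)but-3-enoyl]-1,3-oxazolidin-2-one F4. LiBH4 reduction of F4 gives (2R)-2-(4-benzyloxy-3-methoxybenzyl)but-3-en-1-ol F5. Methylenation of 2 with Ph3P=CH2 gives 4-benzyloxy-3,5-dimethoxystyrene F6. Cross-metathesis of F5 with F6 (second-generation Grubbs catalyst, RuCl2(=CHPh)(PCy3)(H2IMes), CH2Cl2, 40 °C) should give the (E)-alkene 13.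

**Step 8.** Lactol 17 is in equilibrium with an open hydroxy aldehyde whose C2 is enolisable. Epimerisation at C2 followed by reclosure to a cis-fused ring, or dehydration of the lactol, would erode the all-trans configuration before the hydride arrives. Fallback, from 16 to 18: oxidise instead of hydrolyse. CrO3/H2SO4 in acetone at 0 °C, the standard conversion of 2-alkoxytetrahydrofurans into γ-lactones, should turn 16 into the trans-fused C9 γ-lactone F7, in which the carbonyl is C9 on C2 and the ring oxygen sits on C9'. LiAlH4 in THF at 0 °C then reduces F7 quickly to diol 18, leaving no time for base-induced epimerisation at C2.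

**Step 2.** Incomplete (E)-selectivity in the Wittig reaction, or base-induced migration of the double bond, would give isomer mixtures that are carried into the auxiliary chemistry. Fallback, from 2 to 5: build the β,γ-unsaturated acid under thermodynamic control. Wittig reaction of 2 with Ph3P=CHOMe gives the enol ether 2-benzyloxy-1,3-dimethoxy-5-(2-methoxyethenyl)benzene F8. Dilute aqueous acid turns F8 into (4-benzyloxy-3,5-dimethoxyphenyl)acetaldehyde F9. Decarboxylative Knoevenagel–Doebner condensation of F9 with malonic acid (Et3N, 90 °C), the classical route from arylacetaldehydes to (E)-styrylacetic acids, should give 5.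

## Further compounds

F1 | step 7 | (1S,2R,3R)-7-benzyloxy-1-(4-benzyloxy-3,5-dimethoxyphenyl)-6-methoxytetralin with C9 and C9' joined through oxygen as a trans-fused tetrahydrofuran | COc1cc2c(cc1OCc1ccccc1)[C@H](c1cc(OC)c(OCc3ccccc3)c(OC)c1)[C@@H](CO4)[C@H](C4)C2
F2 | step 7 | [(1S,2R,3R)-7-acetoxy-1-(4-acetoxy-3,5-dimethoxyphenyl)-6-methoxy-1,2,3,4-tetrahydronaphthalene-2,3-diyl]bis(methylene) diacetate | COc1cc2c(cc1OC(C)=O)[C@H](c1cc(OC)c(OC(C)=O)c(OC)c1)[C@@H](COC(C)=O)[C@H](COC(C)=O)C2
F3 | step 5 | (R)-4-benzyl-3-[(E)-but-2-enoyl]-1,3-oxazolidin-2-one | C/C=C/C(=O)N1[C@H](Cc2ccccc2)COC1=O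
F4 | step 5 | (R)-4-benzyl-3-[(2R)-2-(4-benzyloxy-3-methoxybenzyl)but-3-enoyl]-1,3-oxazolidin-2-one | COc1cc(C[C@@H](C(=O)N2[C@H](Cc3ccccc3)COC2=O)C=C)ccc1OCc1ccccc1
F5 | step 5 | (2R)-2-(4-benzyloxy-3-methoxybenzyl)but-3-en-1-ol | COc1cc(C[C@@H](CO)C=C)ccc1OCc1ccccc1
F6 | step 5 | 4-benzyloxy-3,5-dimethoxystyrene | COc1cc(C=C)cc(OC)c1OCc1ccccc1
F7 | step 8 | trans-fused γ-lactone of the (1S,2R,3R)-tetralin: carbonyl at C9 on C2, ring oxygen on C9' | COc1cc2c(cc1OCc1ccccc1)[C@H](c1cc(OC)c(OCc3ccccc3)c(OC)c1)[C@@H](C(=O)O4)[C@H](C4)C2
F8 | step 2 | 2-benzyloxy-1,3-dimethoxy-5-(2-methoxyethenyl)benzene (E/Z mixture) | COC=Cc1cc(OC)c(OCc2ccccc2)c(OC)c1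
F9 | step 2 | (4-benzyloxy-3,5-dimethoxyphenyl)acetaldehyde | O=CCc1cc(OC)c(OCc2ccccc2)c(OC)c1
A1 | alternative 1 | 2,3-trans-bis(acetoxymethyl)-7-hydroxy-6-methoxy-1-tetralone, C2 and C3 as in the target | COc1cc2c(cc1O)C(=O)[C@@H](COC(C)=O)[C@H](COC(C)=O)C2
A2 | alternative 1 | 2,3-bis(acetoxymethyl)-1-(4-methoxyfuran-2-yl)hex-5-yn-4-one, stereocentres as in the target | C#CC(=O)[C@@H](COC(C)=O)[C@H](COC(C)=O)Cc1cc(OC)co1
A3 | alternative 2 | all-trans tetralin with C9 acetate, free C9' alcohol, free ring C phenol and ring A benzyl ether | COc1cc2c(cc1OCc1ccccc1)[C@H](c1cc(OC)c(O)c(OC)c1)[C@@H](COC(C)=O)[C@H](CO)C2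
A4 | alternative 2 | 3,4-cis-3-(acetoxymethyl)-4-(4-benzyloxy-3-methoxybenzyl)-2-methoxytetrahydrofuran (both acetal epimers) | O1C(OC)[C@@H](COC(C)=O)[C@H](C1)Cc1ccc(OCc2ccccc2)c(OC)c1
A5 | alternative 2 | syringol (2,6-dimethoxyphenol) | COc1cccc(OC)c1O
A6 | alternative 3 | all-trans dimethyl 7-benzyloxy-1-(4-benzyloxy-3,5-dimethoxyphenyl)-6-methoxytetralin-2,3-dicarboxylate | COc1cc2c(cc1OCc1ccccc1)[C@H](c1cc(OC)c(OCc3ccccc3)c(OC)c1)[C@@H](C(=O)OC)[C@H](C(=O)OC)C2
A7 | alternative 3 | (S)-7-benzyloxy-1-(4-benzyloxy-3,5-dimethoxyphenyl)-6-methoxy-1,4-dihydronaphthalene | COc1cc2c(cc1OCc1ccccc1)[C@H](c1cc(OC)c(OCc3ccccc3)c(OC)c1)C=CC2
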